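**Retrosynthetic overview**
- The oxolane ring, the free 3-OH and the tertiary 8-OAc come last, in one operation: acetolysis of a (3R,4R,7R,8R)-3,4:7,8-bis-epoxide, in which the 7,8-epoxide oxygen opens the 3,4-epoxide and acetic acid opens the resulting epoxonium ion.
- The bis-epoxide comes from double Shi epoxidation of the macrocyclic 3E,7E-diene α-methylene lactone.
- The cis-fused α-methylene lactone (C1 stereocentre, 15(17)-ene) comes from a macrocycle-fused butenolide by face-selective conjugate reduction and α-methylenation.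
- The 14-membered ring is closed at C1–C2, the bond formed in cembrane biosynthesis, from an acyclic geranylgeranyl-type chain: allylic acetate (diphosphate surrogate) plus the terminal butenolide carbon.
- The chain comes from (2E,6E)-farnesyl acetate (C2–C13) and tetronic acid (C14, C1, C15, C16) by a vinylogous Mukaiyama aldol that sets C13 and C14. Ring order: butenolide (bought) → 14-membered carbocycle → two oxiranes → oxolane.

Assumption: cembrane numbering is used for the macrocycles (C1 = ring-fusion carbon bearing C15; C14 = lactone O-bearing carbon; C16 = lactone carbonyl; C17 = exocyclic methylene; methyls on C4, C8, C12).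
Assumption: Ru(OAc)2[(S)-BINAP] adds H2 to the 2-methyl allylic alcohol with the same facial sense as to geraniol (which gives (R)-citronellol); if the sense proves opposite, the (R)-ligand is used.

**Route**

Step 1
Reactants: 1 (2E,6E)-farnesyl acetate
Product: 2 (2E,6E,10E)-12-hydroxy-3,7,11-trimethyldodeca-2,6,10-trien-1-yl acetate
Conditions: SeO2 (0.1 equiv), t-BuOOH (70% aq.), salicylic acid (cat.), CH2Cl2, 0 °C to rt
Reagents that add atoms: tert-butyl hydroperoxide, CC(C)(C)OO; selenium dioxide (catalytic oxygen carrier), O=[Se]=O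
Why: Sharpless–Umbreit allylic oxidation (ene reaction then 2,3-sigmatropic shift) attacks the (E)-methyl of the terminal, most electron-rich alkene, while the 2,3-alkene is deactivated by the allylic acetate; no stereocentre is formed.

Step 2
Reactants: 2 (2E,6E,10E)-12-hydroxy-3,7,11-trimethyldodeca-2,6,10-trien-1-yl acetate
Product: 3 (2E,6E,11S)-12-hydroxy-3,7,11-trimethyldodeca-2,6-dien-1-yl acetate
Conditions: Ru(OAc)2[(S)-BINAP] (1 mol %), H2 (50 atm), MeOH, 25 °C
Reagents that add atoms: none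
Why: Noyori hydroxyl-directed asymmetric hydrogenation reduces only the alkene of the free allylic alcohol (the allylic-acetate alkene and the isolated trisubstituted alkene do not chelate ruthenium), and the (S)-ligand sets C11 (later C12) as S.

Step 3
Reactants: 3 (2E,6E,11S)-12-hydroxy-3,7,11-trimethyldodeca-2,6-dien-1-yl acetate
Product: 4 (2E,6E,11S)-3,7,11-trimethyl-12-oxododeca-2,6-dien-1-yl acetate
Conditions: Dess–Martin periodinane, CH2Cl2, 0 °C to rt
Reagents that add atoms: none
Why: Dess–Martin oxidation gives the α-methyl aldehyde without base, so the stereocentre is not epimerised.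

Step 4
Reactants: 5 tetronic acid (4-hydroxyfuran-2(5H)-one)
Product: 6 4-bromofuran-2(5H)-one
Conditions: (COBr)2, DMF (cat.), CH2Cl2, 0 °C to rt
Reagents that add atoms: oxalyl bromide, O=C(Br)C(=O)Br
Why: Vilsmeier-type activation of the vinylogous acid followed by addition–elimination of bromide; no stereocentre.

Step 5
Reactants: 4 (2E,6E,11S)-3,7,11-trimethyl-12-oxododeca-2,6-dien-1-yl acetate; 6 4-bromofuran-2(5H)-one
Product: 8 (5S)-4-bromo-5-[(1R,2S,6E,10E)-12-acetoxy-1-hydroxy-2,6,10-trimethyldodeca-6,10-dien-1-yl]furan-2(5H)-one, via silyloxyfuran 7 (not isolated)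
Conditions: 6, TBSOTf, i-Pr2NEt, CH2Cl2, 0 °C; then 4, BF3·OEt2, −78 °C
Reagents that add atoms: none
Why: vinylogous Mukaiyama aldol at the γ-carbon of the silyloxyfuran through an open transition state, in which Felkin–Anh attack on the α-methyl aldehyde sets C13 syn to the C12 methyl and the usual threo preference of Lewis-acid silyloxyfuran additions (expected to be reinforced by the bromine next to the reacting carbon) sets C14; minor diastereomers are removed here by chromatography.

Step 6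
Reactants: 8 (5S)-4-bromo-5-[(1R,2S,6E,10E)-12-acetoxy-1-hydroxy-2,6,10-trimethyldodeca-6,10-dien-1-yl]furan-2(5H)-one
Product: 9 (5S)-4-bromo-5-[(1R,2S,6E,10E)-1,12-diacetoxy-2,6,10-trimethyldodeca-6,10-dien-1-yl]furan-2(5H)-one
Conditions: Ac2O, Sc(OTf)3 (1 mol %), MeCN, −20 °C
Reagents that add atoms: acetic anhydride, CC(=O)OC(C)=O
Why: Lewis-acid-catalysed acetylation without amine base, because base would cause E1cB loss of the new acetate from the acidic γ-position of the butenolide; configuration is untouched.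

Step 7
Reactants: 9 (5S)-4-bromo-5-[(1R,2S,6E,10E)-1,12-diacetoxy-2,6,10-trimethyldodeca-6,10-dien-1-yl]furan-2(5H)-one
Product: 11 (3E,7E,12S,13R,14R)-13-acetoxycembra-1(15),3,7-trien-16,14-olide, via vinylstannane 10 (not isolated)
Conditions: Pd(PPh3)4 (10 mol %), (Me3Sn)2 (1.05 equiv), LiCl, 1,4-dioxane, 80 °C, slow addition to 1 mM
Reagents that add atoms: none
Why: Proposed new method: zerovalent palladium inserts first into the electron-poor vinyl C–Br bond and (Me3Sn)2 turns it into vinylstannane 10, which is then captured intramolecularly by the π-allylpalladium species from the primary allylic acetate, reductive elimination at the unhindered allyl terminus closing the 14-membered ring at C1–C2 with retention of the 3E geometry and no new stereocentre; the closest known reactions are Stille–Kelly ditin-mediated intramolecular couplings and sp2–sp3 Stille macrocyclisations of vinylstannanes with allylic acetates.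

Step 8
Reactants: 11 (3E,7E,12S,13R,14R)-13-acetoxycembra-1(15),3,7-trien-16,14-olide
Product: 13 (1S,3E,7E,12S,13R,14R)-13-acetoxy-17-(dimethylamino)cembra-3,7-dien-16,14-olide (C15 epimers), via silyl ketene acetal 12 (not isolated)
Conditions: Cu(OAc)2·H2O (5 mol %), 1,2-bis(diphenylphosphino)benzene (5 mol %), PhMe2SiH, toluene, rt; then Me2N=CH2+ I−, CH2Cl2, 0 °C to rt; aq. NaHCO3 work-up
Reagents that add atoms: N,N-dimethylmethyleneiminium iodide (Eschenmoser's salt), C=[N+](C)C.[I-]
Why: copper hydride 1,4-reduction delivers hydride to C1 from the butenolide face opposite the C13 side of the macrocycle, giving the cis ring fusion (C1 S), and the silyl ketene acetal is trapped at C15 by the iminium salt in a Mannich reaction.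

Step 9
Reactants: 13 (1S,3E,7E,12S,13R,14R)-13-acetoxy-17-(dimethylamino)cembra-3,7-dien-16,14-olide
Product: 15 (1S,3E,7E,12S,13R,14R)-13-acetoxycembra-3,7,15(17)-trien-16,14-olide, via ammonium iodide 14 (not isolated)
Conditions: MeI, THF, rt; then aq. NaHCO3, CH2Cl2, rt
Reagents that add atoms: none
Why: N-methylation followed by E1cB (Hofmann-type) loss of trimethylamine gives the 15(17)-exo-methylene lactone; the C15 centre disappears and no other centre is touched.

Step 10
Reactants: 15 (1S,3E,7E,12S,13R,14R)-13-acetoxycembra-3,7,15(17)-trien-16,14-olide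
Product: 16 (1S,3R,4R,7R,8R,12S,13R,14R)-13-acetoxy-3,4:7,8-diepoxycembr-15(17)-en-16,14-olide
Conditions: D-fructose-derived Shi ketone (0.6 equiv), KHSO5 (as 2KHSO5·KHSO4·K2SO4), K2CO3, Bu4NHSO4, MeCN/dimethoxymethane/aq. Na2B4O7 buffer (pH 10.5), 0 °C
Reagents that add atoms: potassium peroxymonosulfate, [K+].[O-]S(=O)(=O)OO
Why: Shi asymmetric epoxidation, in which the chiral dioxirane attacks both electron-rich E-trisubstituted alkenes through the spiro transition state to give R,R-epoxides under reagent control, while the electron-poor exocyclic methylene is inert.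

Step 11
Reactants: 16 (1S,3R,4R,7R,8R,12S,13R,14R)-13-acetoxy-3,4:7,8-diepoxycembr-15(17)-en-16,14-olide
Product: 18 (1S,3R,4S,7R,8S,12S,13R,14R)-8,13-diacetoxy-4,7-epoxy-3-hydroxycembr-15(17)-en-16,14-olide (CID10479028), via epoxonium ion 17 (not isolated)
Conditions: glacial AcOH, 30 °C
Reagents that add atoms: acetic acid, CC(=O)O
Why: acid-mediated transannular epoxide-opening cascade, in which the 7,8-epoxide oxygen opens the protonated 3,4-epoxide at tertiary C4 in the favoured 5-exo mode with inversion (oxolane, C4 S, free 3R-OH) and acetic acid opens the epoxonium ion at tertiary C8 with inversion (C8 S acetate), C3 and C7 keeping their oxygen and configuration.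

**Compound list**
1 | (2E,6E)-farnesyl acetate [(2E,6E)-3,7,11-trimethyldodeca-2,6,10-trien-1-yl acetate] | CC(C)=CCC/C(C)=C/CC/C(C)=C/COC(C)=O | starting material
2 | (2E,6E,10E)-12-hydroxy-3,7,11-trimethyldodeca-2,6,10-trien-1-yl acetate | OC/C(C)=C/CC/C(C)=C/CC/C(C)=C/COC(C)=O | intermediate
3 | (2E,6E,11S)-12-hydroxy-3,7,11-trimethyldodeca-2,6-dien-1-yl acetate | OC[C@@H](C)CCC/C(C)=C/CC/C(C)=C/COC(C)=O | intermediate
4 | (2E,6E,11S)-3,7,11-trimethyl-12-oxododeca-2,6-dien-1-yl acetate | O=C[C@@H](C)CCC/C(C)=C/CC/C(C)=C/COC(C)=O | intermediate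
5 | tetronic acid (4-hydroxyfuran-2(5H)-one) | OC1=CC(=O)OC1 | starting material
6 | 4-bromofuran-2(5H)-one | BrC1=CC(=O)OC1 | intermediate
7 | [(4-bromofuran-2-yl)oxy](tert-butyl)dimethylsilane | CC(C)(C)[Si](C)(C)Oc1cc(Br)co1 | intermediate
8 | (5S)-4-bromo-5-[(1R,2S,6E,10E)-12-acetoxy-1-hydroxy-2,6,10-trimethyldodeca-6,10-dien-1-yl]furan-2(5H)-one | O=C1C=C(Br)[C@H]([C@H](O)[C@@H](C)CCC/C(C)=C/CC/C(C)=C/COC(C)=O)O1 | intermediate
9 | (5S)-4-bromo-5-[(1R,2S,6E,10E)-1,12-diacetoxy-2,6,10-trimethyldodeca-6,10-dien-1-yl]furan-2(5H)-one | O=C1C=C(Br)[C@H]([C@H](OC(C)=O)[C@@H](C)CCC/C(C)=C/CC/C(C)=C/COC(C)=O)O1 | intermediate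
10 | (5S)-5-[(1R,2S,6E,10E)-1,12-diacetoxy-2,6,10-trimethyldodeca-6,10-dien-1-yl]-4-(trimethylstannyl)furan-2(5H)-one | O=C1C=C([Sn](C)(C)C)[C@H]([C@H](OC(C)=O)[C@@H](C)CCC/C(C)=C/CC/C(C)=C/COC(C)=O)O1 | intermediate
11 | (3E,7E,12S,13R,14R)-13-acetoxycembra-1(15),3,7-trien-16,14-olide (14-membered carbocycle fused at C1/C14 to a butenolide) | O=C1O[C@H]2[C@H](OC(C)=O)[C@@H](C)CCC/C(C)=C/CC/C(C)=C/CC2=C1 | intermediate
12 | dimethyl(phenyl)silyl ketene acetal of (1S,3E,7E,12S,13R,14R)-13-acetoxycembra-3,7-dien-16,14-olide (C15=C16–OSiMe2Ph) | C1=C(O[Si](C)(C)c3ccccc3)O[C@H]2[C@H](OC(C)=O)[C@@H](C)CCC/C(C)=C/CC/C(C)=C/C[C@@H]12 | intermediate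
13 | (1S,3E,7E,12S,13R,14R)-13-acetoxy-17-(dimethylamino)cembra-3,7-dien-16,14-olide (C15 epimers) | CN(C)CC1C(=O)O[C@H]2[C@H](OC(C)=O)[C@@H](C)CCC/C(C)=C/CC/C(C)=C/C[C@@H]12 | intermediate
14 | N-methyl ammonium iodide of 13 (17-trimethylammonio lactone iodide) | C[N+](C)(C)CC1C(=O)O[C@H]2[C@H](OC(C)=O)[C@@H](C)CCC/C(C)=C/CC/C(C)=C/C[C@@H]12.[I-] | intermediate
15 | (1S,3E,7E,12S,13R,14R)-13-acetoxycembra-3,7,15(17)-trien-16,14-olide | C=C1C(=O)O[C@H]2[C@H](OC(C)=O)[C@@H](C)CCC/C(C)=C/CC/C(C)=C/C[C@@H]12 | intermediate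
16 | (1S,3R,4R,7R,8R,12S,13R,14R)-13-acetoxy-3,4:7,8-diepoxycembr-15(17)-en-16,14-olide | C=C1C(=O)O[C@H]2[C@H](OC(C)=O)[C@@H](C)CCC[C@@]3(C)O[C@@H]3CC[C@@]4(C)O[C@@H]4C[C@@H]12 | intermediate
17 | bicyclic epoxonium ion (oxygen bonded to C4, C7 and C8; 3R-OH; 4S,7R,8R) as its acetate | C=C1C(=O)O[C@H]2[C@H](OC(C)=O)[C@@H](C)CCC[C@@]3(C)[O+]4[C@@H]3CC[C@@]4(C)[C@H](O)C[C@@H]12.CC(=O)[O-] | intermediate
18 | (1S,3R,4S,7R,8S,12S,13R,14R)-8,13-diacetoxy-4,7-epoxy-3-hydroxycembr-15(17)-en-16,14-olide (CID10479028) | C=C1C(=O)O[C@H]2[C@H](OC(C)=O)[C@@H](C)CCC[C@](C)(OC(C)=O)[C@H]3CC[C@](C)(O3)[C@H](O)C[C@@H]12 | target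

**Step count**
Total steps: 11. Longest linear sequence: 10 (steps 1, 2, 3, 5, 6, 7, 8, 9, 10, 11 from 1; step 4 is the side branch).

**Three steps most likely to fail**

Step 5 (open-chain vinylogous aldol). The Felkin/threo selectivity of the 4-bromo silyloxyfuran is untested, and the Lewis acid could trigger an ene cyclisation of 4. The fallback reverses the order of the two C–C bond formations so that the aldol becomes the ring closure. It sets out from 6 and 4 and comes back at 11. Stannylation of 6 with (Bu3Sn)2 and Pd(PPh3)4 gives 4-(tributylstannyl)furan-2(5H)-one F1. Intermolecular Stille coupling of F1 with the allylic acetate of 4 (Pd2(dba)3, AsPh3, LiCl, NMP) gives (2S,6E,10E)-2,6,10-trimethyl-12-(5-oxo-2,5-dihydrofuran-3-yl)dodeca-6,10-dienal F2. TBSOTf and i-Pr2NEt at high dilution convert it into the silyloxyfuran aldehyde F3, which BF3·OEt2 closes at C13–C14 to (3E,7E,12S,13R,14R)-13-hydroxycembra-1(15),3,7-trien-16,14-olide F4; here the 14-membered transition state, not open-chain selectivity, chooses the faces. Acetylation (Ac2O, Sc(OTf)3) gives 11.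

Step 7 (one-pot stannylation and macrocyclisation). Ditin may also stannylate the allylic acetate, or oligomers may form. The fallback installs the tin before the two reacting ends are in one molecule. It sets out from 6 and 4 and comes back at 10, now as an isolated compound. (Me3Sn)2 and Pd(PPh3)4 convert 6 into 4-(trimethylstannyl)furan-2(5H)-one F5. TBSOTf and i-Pr2NEt give tert-butyldimethyl{[4-(trimethylstannyl)furan-2-yl]oxy}silane F6. Vinylogous aldol with 4 under a mild Lewis acid gives (5S)-5-[(1R,2S,6E,10E)-12-acetoxy-1-hydroxy-2,6,10-trimethyldodeca-6,10-dien-1-yl]-4-(trimethylstannyl)furan-2(5H)-one F7, and acetylation gives 10. A conventional high-dilution Stille macrocyclisation (Pd2(dba)3, AsPh3, LiCl, NMP, 50 °C) then leads to 11.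

Step 11 (acetolysis cascade). Neutral acetic acid may activate the epoxides too weakly, or capture of the epoxonium ion at tertiary C8 may lose to elimination or to the 4,8-ether. The fallback ends the cascade with water and acetylates afterwards. It sets out from 16 and comes back at 18. Catalytic HClO4 in THF/H2O gives (1S,3R,4S,7R,8S,12S,13R,14R)-13-acetoxy-4,7-epoxy-3,8-dihydroxycembr-15(17)-en-16,14-olide F8. TESCl and imidazole silylate only the secondary 3-OH to give the 3-O-triethylsilyl ether F9. Forced acetylation of the tertiary 8-OH (Ac2O, 4-pyrrolidinopyridine, Et3N, 40 °C) gives the 3-O-triethylsilyl 8,13-diacetate F10. HF·pyridine removes the silyl group to give 18.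

**Further compounds**
F1 | step 5 | 4-(tributylstannyl)furan-2(5H)-one | CCCC[Sn](CCCC)(CCCC)C1=CC(=O)OC1
F2 | step 5 | (2S,6E,10E)-2,6,10-trimethyl-12-(5-oxo-2,5-dihydrofuran-3-yl)dodeca-6,10-dienal | O=C[C@@H](C)CCC/C(C)=C/CC/C(C)=C/CC1=CC(=O)OC1
F3 | step 5 | (2S,6E,10E)-12-[5-(tert-butyldimethylsilyloxy)furan-3-yl]-2,6,10-trimethyldodeca-6,10-dienal | O=C[C@@H](C)CCC/C(C)=C/CC/C(C)=C/Cc1coc(O[Si](C)(C)C(C)(C)C)c1
F4 | step 5 | (3E,7E,12S,13R,14R)-13-hydroxycembra-1(15),3,7-trien-16,14-olide | O=C1O[C@H]2[C@H](O)[C@@H](C)CCC/C(C)=C/CC/C(C)=C/CC2=C1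
F5 | step 7 | 4-(trimethylstannyl)furan-2(5H)-one | C[Sn](C)(C)C1=CC(=O)OC1
F6 | step 7 | tert-butyldimethyl{[4-(trimethylstannyl)furan-2-yl]oxy}silane | CC(C)(C)[Si](C)(C)Oc1cc([Sn](C)(C)C)co1
F7 | step 7 | (5S)-5-[(1R,2S,6E,10E)-12-acetoxy-1-hydroxy-2,6,10-trimethyldodeca-6,10-dien-1-yl]-4-(trimethylstannyl)furan-2(5H)-one | O=C1C=C([Sn](C)(C)C)[C@H]([C@H](O)[C@@H](C)CCC/C(C)=C/CC/C(C)=C/COC(C)=O)O1
F8 | step 11 | (1S,3R,4S,7R,8S,12S,13R,14R)-13-acetoxy-4,7-epoxy-3,8-dihydroxycembr-15(17)-en-16,14-olide | C=C1C(=O)O[C@H]2[C@H](OC(C)=O)[C@@H](C)CCC[C@](C)(O)[C@H]3CC[C@](C)(O3)[C@H](O)C[C@@H]12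
F9 | step 11 | 3-O-triethylsilyl ether of F8 | C=C1C(=O)O[C@H]2[C@H](OC(C)=O)[C@@H](C)CCC[C@](C)(O)[C@H]3CC[C@](C)(O3)[C@H](O[Si](CC)(CC)CC)C[C@@H]12
F10 | step 11 | 3-O-triethylsilyl ether of 18 | C=C1C(=O)O[C@H]2[C@H](OC(C)=O)[C@@H](C)CCC[C@](C)(OC(C)=O)[C@H]3CC[C@](C)(O3)[C@H](O[Si](CC)(CC)CC)C[C@@H]12
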